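**Retrosynthetic overview**
- Feature: ring A is fully substituted, with O at C5, C7 and C8a and prenyl at C6 and C8. C4a is its one carbon carrying neither, and it sits ortho to the C8a oxygen (O1).
- Ring C is cut at C4–C4a and O1–C2. The C2–C3–C4 unit with ring B is first hung on the future O1 as an aryl 2-aryl-3-methoxyacrylate, then moved to C4a by light (photo-Fries) and closed with loss of methanol.
- The ester is cut at its O–acyl bond into 3,5-bis(MOM)-2,4-diprenylphenol and a MOM-protected 2-aryl-3-methoxyacrylic acid.
- Phenol: from phloroglucinol, with the C6 prenyl set by directed lithiation between two MOM ethers and the C8 prenyl by Claisen shift of a 1,1-dimethylallyl ether, which also frees the hydroxyl. Acid: from 2,4-dihydroxyphenylacetic acid by formylation, O-methylation and saponification.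
- Ring order: rings A and B are bought, ring C is the only ring made (penultimate step), and the four MOM ethers leave last.

Key step: step 12

Remark: the target has no stereocentre. The E geometry drawn for the enol ethers is the one expected from the O-methylation, and it is erased when ring C closes.

Step 1
Reactants: 1 2-methylbut-3-en-2-ol
Product: 3 methyl 2-methylbut-3-en-2-yl carbonate, via lithium alkoxide 2 (not isolated)
Conditions: n-BuLi (1.0 equiv), THF, −78 °C; then ClCO2Me, −78 °C → rt
Reagents that add atoms: methyl chloroformate, COC(=O)Cl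
Why: Acylation of a preformed tertiary lithium alkoxide with a chloroformate (carbonate formation) is fast at low temperature and never exposes the ionisable tertiary allylic alcohol to acid.

Step 2
Reactants: 4 phloroglucinol
Product: 5 3,5-bis(methoxymethoxy)phenol
Conditions: MOMCl (2.0 equiv), i-Pr2NEt (2.2 equiv), THF, 0 °C → rt; chromatography
Reagents that add atoms: chloromethyl methyl ether (MOMCl), COCCl
Why: Williamson-type O-alkylation of phenols with a chloromethyl ether; the three hydroxyls are equivalent, so only the degree of alkylation has to be limited by stoichiometry, and this statistical separation falls on the cheapest material of the route.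

Step 3
Reactants: 5 3,5-bis(methoxymethoxy)phenol; 3 methyl 2-methylbut-3-en-2-yl carbonate
Product: 6 1,3-bis(methoxymethoxy)-5-(2-methylbut-3-en-2-yloxy)benzene
Conditions: Pd(PPh3)4 (5 mol %), THF, 0 °C, short reaction time
Reagents that add atoms: none
Why: Tsuji–Trost decarboxylative O-allylation; zerovalent palladium ionises the carbonate, the liberated methoxide deprotonates the phenol, and under kinetic control at low temperature the phenoxide attacks the tertiary terminus of the 1,1-dimethyl-π-allyl complex, the usual entry to aryl 1,1-dimethylallyl ethers.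

Step 4
Reactants: 6 1,3-bis(methoxymethoxy)-5-(2-methylbut-3-en-2-yloxy)benzene; 7 prenyl bromide (1-bromo-3-methylbut-2-ene)
Product: 9 1,3-bis(methoxymethoxy)-2-(3-methylbut-2-enyl)-5-(2-methylbut-3-en-2-yloxy)benzene, via aryllithium 8 (not isolated)
Conditions: n-BuLi (1.1 equiv), THF, −20 → 0 °C; then 7, −78 °C → rt
Reagents that add atoms: none
Why: Directed ortho metalation; the carbon between the two MOM ethers is the most acidic and best chelated site, the bulky tertiary ether (no α-hydrogen, hence no Wittig rearrangement) shields the other two ring positions, and the aryllithium is alkylated at the CH2 end of the primary allylic bromide.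

Step 5
Reactants: 9 1,3-bis(methoxymethoxy)-2-(3-methylbut-2-enyl)-5-(2-methylbut-3-en-2-yloxy)benzene
Product: 10 3,5-bis(methoxymethoxy)-2,4-bis(3-methylbut-2-enyl)phenol
Conditions: PhMe, 110 °C, sealed tube, N2
Reagents that add atoms: none
Why: Aromatic Claisen rearrangement; the [3,3] shift turns the 1,1-dimethylallyl unit into a normal prenyl group at either of the two equivalent free ortho carbons, and tautomerisation frees exactly the hydroxyl that is to be acylated, leaving one ortho C–H.

Step 6
Reactants: 11 2,4-dihydroxyphenylacetic acid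
Product: 12 methyl 2-(2,4-dihydroxyphenyl)acetate
Conditions: MeOH, H2SO4 (cat.), reflux
Reagents that add atoms: methanol, CO
Why: Fischer esterification; the large excess of methanol keeps the ortho-hydroxy acid from resting as its benzofuranone lactone.

Step 7
Reactants: 12 methyl 2-(2,4-dihydroxyphenyl)acetate
Product: 13 methyl 2-[2,4-bis(methoxymethoxy)phenyl]acetate
Conditions: MOMCl (2.5 equiv), i-Pr2NEt (3 equiv), CH2Cl2, 0 °C → rt
Reagents that add atoms: chloromethyl methyl ether (MOMCl), COCCl
Why: O-alkylation of both phenols under amine base, which is too weak to touch the ester or its benzylic CH2.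

Step 8
Reactants: 13 methyl 2-[2,4-bis(methoxymethoxy)phenyl]acetate; 14 methyl formate
Product: 15 methyl 2-[2,4-bis(methoxymethoxy)phenyl]-3-hydroxyprop-2-enoate (enol of the α-formyl ester)
Conditions: NaH (2.5 equiv), 14 (excess), THF, 0 °C → rt; then AcOH to pH 6, 0 °C
Reagents that add atoms: none
Why: Crossed Claisen condensation with a non-enolisable formate, driven by formation of the stabilised sodium enolate, the standard first stage in building β-methoxyacrylate units on ortho-substituted arylacetates.

Step 9
Reactants: 15 methyl 2-[2,4-bis(methoxymethoxy)phenyl]-3-hydroxyprop-2-enoate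
Product: 16 methyl (E)-2-[2,4-bis(methoxymethoxy)phenyl]-3-methoxyprop-2-enoate
Conditions: Me2SO4 (1.2 equiv), K2CO3 (1.5 equiv), DMF, rt
Reagents that add atoms: dimethyl sulfate, COS(=O)(=O)OC
Why: O-methylation of the ambident formyl-ester enolate with a hard electrophile in a dipolar aprotic solvent should give the enol ether, normally as the E isomer, and the geometry has no bearing on the later ring closure.

Step 10
Reactants: 16 methyl (E)-2-[2,4-bis(methoxymethoxy)phenyl]-3-methoxyprop-2-enoate
Product: 17 (E)-2-[2,4-bis(methoxymethoxy)phenyl]-3-methoxyprop-2-enoic acid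
Conditions: LiOH·H2O (3 equiv), THF/MeOH/H2O, 45 °C; then 1 M HCl to pH 4, 0 °C
Reagents that add atoms: lithium hydroxide, [Li+].[OH-]
Why: Saponification by acyl–oxygen cleavage; the MOM acetals and the enol ether are stable to base, and the brief, cold acidification to pH 4 spares both.

Step 11
Reactants: 10 3,5-bis(methoxymethoxy)-2,4-bis(3-methylbut-2-enyl)phenol; 17 (E)-2-[2,4-bis(methoxymethoxy)phenyl]-3-methoxyprop-2-enoic acid
Product: 18 3,5-bis(methoxymethoxy)-2,4-bis(3-methylbut-2-enyl)phenyl (E)-2-[2,4-bis(methoxymethoxy)phenyl]-3-methoxyprop-2-enoate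
Conditions: DCC (1.2 equiv), DMAP (0.2 equiv), CH2Cl2, 0 °C → rt
Reagents that add atoms: none
Why: Steglich esterification; carbodiimide/DMAP activation is free of HCl and avoids an acid chloride, which would strip the acetals and let the 2'-oxygen lactonise onto the acyl carbon, while the phenol has one open ortho side and is nucleophilic enough for the acylpyridinium.

Step 12
Reactants: 18 3,5-bis(methoxymethoxy)-2,4-bis(3-methylbut-2-enyl)phenyl (E)-2-[2,4-bis(methoxymethoxy)phenyl]-3-methoxyprop-2-enoate
Product: 20 3-[2,4-bis(methoxymethoxy)phenyl]-5,7-bis(methoxymethoxy)-6,8-bis(3-methylbut-2-enyl)chromen-4-one, via ortho-hydroxyaryl ketone 19 (not isolated)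
Conditions: hν (254 nm, low-pressure Hg lamps, quartz or FEP flow coil), degassed MeCN (5 mM), N2, 20 °C; lamp off, then DBU (0.2 equiv), 20 → 40 °C
Reagents that add atoms: none
Why: Excitation of the aryl ester breaks the ArO–C(=O) bond homolytically to a singlet, solvent-caged aryloxyl/alkenoyl radical pair; the alkenoyl radical loses CO only slowly, so it recombines in the cage at a ring carbon ortho to oxygen and the dienone tautomerises to ketone 19 (C4–C4a bond), which is the photo-Fries rearrangement as known for aryl cinnamates and aryl 3-methylbut-2-enoates on their way to 2'-hydroxychalcones and chroman-4-ones. The regioselectivity needed is coupling at the future C4a alone, and the substrate secures it: the aryloxyl spin density lies on the two ortho carbons and the para carbon, two of these carry prenyl groups so that coupling there gives non-enolisable dienones that can only fall apart again, and only the remaining ortho C–H position can aromatise irreversibly. Catalytic DBU then lets the single free phenol of 19 add to the methoxy-bearing enone carbon and expel methoxide (oxa-Michael addition–elimination, 6-endo-trig), forming O1–C2 and closing ring C, the same closure that ends the formylation route from 2-hydroxydeoxybenzoins to isoflavones. The chemoselectivity of this closure rests on the MOM ethers, above all the one on the 2'-oxygen, which otherwise could add to the same carbon and give a benzofuran. E/Z isomerisation of the enol ether under the lamp costs photons only, since both isomers rearrange and both close to the same chromone, and no stereocentre is formed. The irradiation is run neutral, aprotic and free of oxygen, a medium in which acetals and trisubstituted alkenes should persist, unlike under AlCl3 or BF3.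

Step 13
Reactants: 20 3-[2,4-bis(methoxymethoxy)phenyl]-5,7-bis(methoxymethoxy)-6,8-bis(3-methylbut-2-enyl)chromen-4-one
Product: 21 3-(2,4-dihydroxyphenyl)-5,7-dihydroxy-6,8-bis(3-methylbut-2-enyl)chromen-4-one (target)
Conditions: conc. aq. HCl (cat.), MeOH, 40 °C, stopped as soon as the last MOM ether is gone
Reagents that add atoms: none
Why: Acid-catalysed transacetalisation of the four aryl MOM ethers to methanol, a deprotection widely used on prenylated flavonoids, which under dilute acid and mild heating should be faster than protonation of the prenyl alkenes.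

**Compound list**
1 | 2-methylbut-3-en-2-ol | CC(C)(O)C=C | starting material
2 | lithium 2-methylbut-3-en-2-olate | CC(C)([O-])C=C.[Li+] | intermediate
3 | methyl 2-methylbut-3-en-2-yl carbonate | COC(=O)OC(C)(C)C=C | intermediate
4 | phloroglucinol | Oc1cc(O)cc(O)c1 | starting material
5 | 3,5-bis(methoxymethoxy)phenol | COCOc1cc(O)cc(OCOC)c1 | intermediate
6 | 1,3-bis(methoxymethoxy)-5-(2-methylbut-3-en-2-yloxy)benzene | COCOc1cc(OCOC)cc(OC(C)(C)C=C)c1 | intermediate
7 | prenyl bromide (1-bromo-3-methylbut-2-ene) | CC(C)=CCBr | starting material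
8 | [2,6-bis(methoxymethoxy)-4-(2-methylbut-3-en-2-yloxy)phenyl]lithium | [Li]c1c(OCOC)cc(OC(C)(C)C=C)cc1OCOC | intermediate
9 | 1,3-bis(methoxymethoxy)-2-(3-methylbut-2-enyl)-5-(2-methylbut-3-en-2-yloxy)benzene | COCOc1cc(OC(C)(C)C=C)cc(OCOC)c1CC=C(C)C | intermediate
10 | 3,5-bis(methoxymethoxy)-2,4-bis(3-methylbut-2-enyl)phenol | COCOc1cc(O)c(CC=C(C)C)c(OCOC)c1CC=C(C)C | intermediate
11 | 2,4-dihydroxyphenylacetic acid | OC(=O)Cc1ccc(O)cc1O | starting material
12 | methyl 2-(2,4-dihydroxyphenyl)acetate | COC(=O)Cc1ccc(O)cc1O | intermediate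
13 | methyl 2-[2,4-bis(methoxymethoxy)phenyl]acetate | COC(=O)Cc1ccc(OCOC)cc1OCOC | intermediate
14 | methyl formate | COC=O | starting material
15 | methyl 2-[2,4-bis(methoxymethoxy)phenyl]-3-hydroxyprop-2-enoate (enol/aldehyde tautomers, geometry not fixed) | COC(=O)C(=CO)c1ccc(OCOC)cc1OCOC | intermediate
16 | methyl (E)-2-[2,4-bis(methoxymethoxy)phenyl]-3-methoxyprop-2-enoate | CO/C=C(/C(=O)OC)c1ccc(OCOC)cc1OCOC | intermediate
17 | (E)-2-[2,4-bis(methoxymethoxy)phenyl]-3-methoxyprop-2-enoic acid | CO/C=C(/C(=O)O)c1ccc(OCOC)cc1OCOC | intermediate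
18 | 3,5-bis(methoxymethoxy)-2,4-bis(3-methylbut-2-enyl)phenyl (E)-2-[2,4-bis(methoxymethoxy)phenyl]-3-methoxyprop-2-enoate | CO/C=C(/C(=O)Oc1cc(OCOC)c(CC=C(C)C)c(OCOC)c1CC=C(C)C)c1ccc(OCOC)cc1OCOC | intermediate
19 | 1-[2-hydroxy-4,6-bis(methoxymethoxy)-3,5-bis(3-methylbut-2-enyl)phenyl]-2-[2,4-bis(methoxymethoxy)phenyl]-3-methoxyprop-2-en-1-one (E/Z mixture under irradiation) | COC=C(C(=O)c1c(O)c(CC=C(C)C)c(OCOC)c(CC=C(C)C)c1OCOC)c1ccc(OCOC)cc1OCOC | intermediate
20 | 3-[2,4-bis(methoxymethoxy)phenyl]-5,7-bis(methoxymethoxy)-6,8-bis(3-methylbut-2-enyl)chromen-4-one | COCOc1ccc(-c2coc3c(CC=C(C)C)c(OCOC)c(CC=C(C)C)c(OCOC)c3c2=O)c(OCOC)c1 | intermediate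
21 | 3-(2,4-dihydroxyphenyl)-5,7-dihydroxy-6,8-bis(3-methylbut-2-enyl)chromen-4-one | CC(C)=CCc1c(O)c(CC=C(C)C)c2occ(-c3ccc(O)cc3O)c(=O)c2c1O | target

**Step count**
- Total step count: 13.
- Longest linear sequence: 8 (steps 6–13).

**Steps most likely to fail**

1. Step 12.
   - Risk: the excited state may be drained by E/Z isomerisation of the enol ether. The radical pair may escape the solvent cage and simply return the phenol. The strongly absorbing products may screen the ester or undergo secondary photolysis before conversion is useful.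
   - Fallback (from 10 and 13, back at 20): the C4–C4a bond is made by polar chemistry.
   - Phenol 10 is capped (MOMCl, i-Pr2NEt, CH2Cl2) as 1,3,5-tris(methoxymethoxy)-2,4-bis(3-methylbut-2-enyl)benzene F1.
   - Ester 13 is reduced (DIBAL-H, PhMe, −78 °C) to 2-[2,4-bis(methoxymethoxy)phenyl]acetaldehyde F2.
   - n-BuLi (THF, 0 °C) removes the only ring hydrogen of F1, flanked by two MOM ethers, to give [2,4,6-tris(methoxymethoxy)-3,5-bis(3-methylbut-2-enyl)phenyl]lithium F3.
   - F3 adds to F2 at −78 °C to give racemic 2-[2,4-bis(methoxymethoxy)phenyl]-1-[2,4,6-tris(methoxymethoxy)-3,5-bis(3-methylbut-2-enyl)phenyl]ethanol F4.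
   - Dess–Martin periodinane (CH2Cl2, NaHCO3) oxidises F4 to the deoxybenzoin 2-[2,4-bis(methoxymethoxy)phenyl]-1-[2,4,6-tris(methoxymethoxy)-3,5-bis(3-methylbut-2-enyl)phenyl]ethanone F5.
   - Brief p-TsOH (cat.) in MeOH at 0 °C removes one of the two equivalent carbonyl-flanking MOM groups, the most labile ones because the freed phenol is chelated. This gives 1-[2-hydroxy-4,6-bis(methoxymethoxy)-3,5-bis(3-methylbut-2-enyl)phenyl]-2-[2,4-bis(methoxymethoxy)phenyl]ethanone F6.
   - N,N-dimethylformamide dimethyl acetal (PhMe, 90 °C) then supplies C2 and closes ring C to 20.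

2. Step 4.
   - Risk: n-BuLi may attack the allylic ether with allylic displacement of the aryloxide, or lithiation may stay incomplete at the low temperature chosen to prevent that.
   - Fallback (from 5, back at 9): the lithiation is done on a silyl ether and the tertiary allyl ether is installed afterwards.
   - Phenol 5 is silylated (TIPSCl, imidazole, DMF) to [3,5-bis(methoxymethoxy)phenoxy]triisopropylsilane F7.
   - n-BuLi (THF, 0 °C) gives [2,6-bis(methoxymethoxy)-4-(triisopropylsilyloxy)phenyl]lithium F8. The bulky silyl ether blocks its own ortho positions.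
   - Prenyl bromide 7 converts F8 into [3,5-bis(methoxymethoxy)-4-(3-methylbut-2-enyl)phenoxy]triisopropylsilane F9.
   - TBAF (THF, 0 °C) frees 3,5-bis(methoxymethoxy)-4-(3-methylbut-2-enyl)phenol F10.
   - The etherification of step 3 (carbonate 3, Pd(PPh3)4, THF, 0 °C), applied to F10, gives 9.

3. Step 13.
   - Risk: acid-catalysed addition of a freed 5- or 7-hydroxyl to the neighbouring prenyl alkene (closure to a dimethylchroman) may compete with removal of the slowest, doubly flanked 7-O-MOM group.
   - Fallback (from 20, back at 21): the acetals are exchanged for silyl ethers without any Brønsted acid.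
   - TMSOTf and 2,2'-bipyridyl (CH2Cl2, 0 °C → rt) convert each aryl MOM ether into an aryl trimethylsilyl ether. This gives 3-[2,4-bis(trimethylsilyloxy)phenyl]-5,7-bis(trimethylsilyloxy)-6,8-bis(3-methylbut-2-enyl)chromen-4-one F11.
   - Water added at the end hydrolyses F11 to 21 at close to neutral pH.

**Further compounds**
F1 | step 12 | 1,3,5-tris(methoxymethoxy)-2,4-bis(3-methylbut-2-enyl)benzene | COCOc1cc(OCOC)c(CC=C(C)C)c(OCOC)c1CC=C(C)C
F2 | step 12 | 2-[2,4-bis(methoxymethoxy)phenyl]acetaldehyde | O=CCc1ccc(OCOC)cc1OCOC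
F3 | step 12 | [2,4,6-tris(methoxymethoxy)-3,5-bis(3-methylbut-2-enyl)phenyl]lithium | [Li]c1c(OCOC)c(CC=C(C)C)c(OCOC)c(CC=C(C)C)c1OCOC
F4 | step 12 | 2-[2,4-bis(methoxymethoxy)phenyl]-1-[2,4,6-tris(methoxymethoxy)-3,5-bis(3-methylbut-2-enyl)phenyl]ethanol (racemic) | OC(Cc1ccc(OCOC)cc1OCOC)c1c(OCOC)c(CC=C(C)C)c(OCOC)c(CC=C(C)C)c1OCOC
F5 | step 12 | 2-[2,4-bis(methoxymethoxy)phenyl]-1-[2,4,6-tris(methoxymethoxy)-3,5-bis(3-methylbut-2-enyl)phenyl]ethanone | O=C(Cc1ccc(OCOC)cc1OCOC)c1c(OCOC)c(CC=C(C)C)c(OCOC)c(CC=C(C)C)c1OCOC
F6 | step 12 | 1-[2-hydroxy-4,6-bis(methoxymethoxy)-3,5-bis(3-methylbut-2-enyl)phenyl]-2-[2,4-bis(methoxymethoxy)phenyl]ethanone | O=C(Cc1ccc(OCOC)cc1OCOC)c1c(O)c(CC=C(C)C)c(OCOC)c(CC=C(C)C)c1OCOC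
F7 | step 4 | [3,5-bis(methoxymethoxy)phenoxy]triisopropylsilane | COCOc1cc(OCOC)cc(O[Si](C(C)C)(C(C)C)C(C)C)c1
F8 | step 4 | [2,6-bis(methoxymethoxy)-4-(triisopropylsilyloxy)phenyl]lithium | [Li]c1c(OCOC)cc(O[Si](C(C)C)(C(C)C)C(C)C)cc1OCOC
F9 | step 4 | [3,5-bis(methoxymethoxy)-4-(3-methylbut-2-enyl)phenoxy]triisopropylsilane | COCOc1cc(O[Si](C(C)C)(C(C)C)C(C)C)cc(OCOC)c1CC=C(C)C
F10 | step 4 | 3,5-bis(methoxymethoxy)-4-(3-methylbut-2-enyl)phenol | COCOc1cc(O)cc(OCOC)c1CC=C(C)C
F11 | step 13 | 3-[2,4-bis(trimethylsilyloxy)phenyl]-5,7-bis(trimethylsilyloxy)-6,8-bis(3-methylbut-2-enyl)chromen-4-one | CC(C)=CCc1c(O[Si](C)(C)C)c(CC=C(C)C)c2occ(-c3ccc(O[Si](C)(C)C)cc3O[Si](C)(C)C)c(=O)c2c1O[Si](C)(C)C
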